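**Plan**

- Retrosynthesis: the O7 sulfate and the benzyl ethers come off last. Ring C is opened at O1–C2 to a 2-hydroxyaryl ynone. That ynone is cut at O1–C8a and C4a–C4 together, giving ring A as an aryne and ring B with C2–C4 as an arylpropiolic acid.
- Enabling feature: O1 and the C4 carbonyl sit on the adjacent ring A carbons C8a and C4a, and the C5 oxygen flanks C4a. An aryne across C4a–C8a is therefore polarised to take the carboxylate oxygen at C8a and the acyl carbon at C4a.
- Forward: the ring A silyl triflate comes from 3,4,5-trihydroxybenzaldehyde through a symmetric phenol (5 steps) and the ring B acid from 3,4-bis(benzyloxy)benzaldehyde (2 steps). Aryne insertion joins them, ring C closes afterwards by amine-mediated 6-endo cyclisation, and MOM removal, 7-O-sulfation and hydrogenolysis finish the route.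
- Stereochemistry: the target has no stereocentre. The selectivities to control are regiochemical: aryne addition, 6-endo against 5-exo closure, and O7 against O5 sulfation.

Key step: step 8

Remark: the target is drawn as the free hydrogen sulfate, so sulfate monoesters are written in the acid form; in practice the sulfated intermediate would be handled as its triethylammonium salt and the final compound freed from its salt by cation exchange in the cold.

**Route**

Step 1
Reactants: 1 3,4,5-trihydroxybenzaldehyde
Product: 2 4-(benzyloxy)-3,5-dihydroxybenzaldehyde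
Conditions: BnBr (1.0 equiv), NaHCO3, DMF, 40 °C, under N2
Reagents that add atoms: benzyl bromide, BrCc1ccccc1
Why: Williamson etherification under bicarbonate control should alkylate only O4, because the hydroxyl para to the formyl group is by far the most acidic of the three and its phenoxide is the only one formed with this weak base.

Step 2
Reactants: 2 4-(benzyloxy)-3,5-dihydroxybenzaldehyde
Product: 3 4-(benzyloxy)-3,5-bis(methoxymethoxy)benzaldehyde
Conditions: MOMCl, i-Pr2NEt, CH2Cl2, 0 °C to rt
Reagents that add atoms: chloromethyl methyl ether, COCCl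
Why: Standard MOM ether formation (alkylation of the phenols with MOMCl under amine base) should cap the two equivalent hydroxyl groups without touching the aldehyde or the benzyl ether.

Step 3
Reactants: 3 4-(benzyloxy)-3,5-bis(methoxymethoxy)benzaldehyde
Product: 5 4-(benzyloxy)-3,5-bis(methoxymethoxy)phenol, via aryl formate 4 (not isolated)
Conditions: mCPBA, CH2Cl2, 0 °C to rt; then Et3N, MeOH, rt
Reagents that add atoms: 3-chloroperoxybenzoic acid (mCPBA), OOC(=O)c1cccc(Cl)c1
Why: In this Dakin-type Baeyer–Villiger oxidation the electron-rich aryl group, activated by the para benzyloxy substituent, migrates in preference to hydride to give formate 4, which triethylamine in methanol transesterifies in the same flask.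

Step 4
Reactants: 5 4-(benzyloxy)-3,5-bis(methoxymethoxy)phenol
Product: 6 4-(benzyloxy)-2-bromo-3,5-bis(methoxymethoxy)phenol
Conditions: NBS (1.0 equiv), CH2Cl2, −78 to 0 °C
Reagents that add atoms: N-bromosuccinimide, O=C1CCC(=O)N1Br
Why: Electrophilic aromatic bromination can only occur at the two equivalent positions ortho to the hydroxyl group, and one equivalent of NBS at low temperature should stop at the monobromide because the first bromine deactivates the ring.

Step 5
Reactants: 6 4-(benzyloxy)-2-bromo-3,5-bis(methoxymethoxy)phenol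
Product: 9 4-(benzyloxy)-3,5-bis(methoxymethoxy)-2-(trimethylsilyl)phenyl trifluoromethanesulfonate, via silyl ether 7 (not isolated), via lithium silylphenoxide 8 (not isolated)
Conditions: HMDS, THF, 70 °C, then evaporation; n-BuLi, THF, −100 to −78 °C; Tf2O, −78 °C to rt
Reagents that add atoms: hexamethyldisilazane, C[Si](C)(C)N[Si](C)(C)C; trifluoromethanesulfonic anhydride, O=S(=O)(OS(=O)(=O)C(F)(F)F)C(F)(F)F
Why: Silylation of the phenol, bromine–lithium exchange, retro-Brook rearrangement (1,3 O-to-C silyl shift) and triflation of the resulting phenoxide is the standard entry to 2-silylaryl triflates from 2-bromophenols, and at −100 °C the exchange is much faster than metalation directed by the MOM groups.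

Step 6
Reactants: 10 3,4-bis(benzyloxy)benzaldehyde
Product: 11 1,2-bis(benzyloxy)-4-(2,2-dibromoethenyl)benzene
Conditions: CBr4, PPh3, CH2Cl2, 0 °C
Reagents that add atoms: carbon tetrabromide, BrC(Br)(Br)Br
Why: The first stage of the Corey–Fuchs homologation, a Wittig-type olefination of the aldehyde by the dibromomethylene ylide from CBr4 and PPh3, is routine for electron-rich benzaldehydes.

Step 7
Reactants: 11 1,2-bis(benzyloxy)-4-(2,2-dibromoethenyl)benzene
Product: 13 3-[3,4-bis(benzyloxy)phenyl]prop-2-ynoic acid, via lithium acetylide 12 (not isolated)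
Conditions: n-BuLi (2.2 equiv), THF, −78 °C; CO2, −78 °C to rt; aq. HCl work-up
Reagents that add atoms: carbon dioxide, O=C=O
Why: The second stage of the Corey–Fuchs sequence turns the dibromoalkene into lithium acetylide 12 with two equivalents of n-BuLi, and carboxylation of the acetylide with CO2 followed by acidification gives the propiolic acid.

Step 8
Reactants: 9 4-(benzyloxy)-3,5-bis(methoxymethoxy)-2-(trimethylsilyl)phenyl trifluoromethanesulfonate (1.0 equiv); 13 3-[3,4-bis(benzyloxy)phenyl]prop-2-ynoic acid (1.3 equiv)
Product: 15 1-[3-(benzyloxy)-6-hydroxy-2,4-bis(methoxymethoxy)phenyl]-3-[3,4-bis(benzyloxy)phenyl]prop-2-yn-1-one, via aryne 14 (not isolated)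
Conditions: CsF (4 equiv, 13 stirred with it first), THF, 125 °C, sealed tube; aq. NH4Cl work-up
Reagents that add atoms: none
Why: Fluoride removes the silyl group of 9 with loss of triflate to give aryne 14, while the excess CsF has already turned 13 into its caesium carboxylate in aprotic THF. Attack of a carboxylate oxygen on C8a leaves a carbanion on C4a, which closes onto the adjacent ester carbonyl (4-exo-trig), and collapse of the strained benzoxetene alkoxide delivers the ketone and the phenoxide, so that O1–C8a and C4a–C4 arise in one operation without closing any ring of the target. The closest known reaction type is the fluoride-induced insertion of arynes into the acyl C–O bond of carboxylic acids, which gives 2-hydroxyaryl ketones and amounts to an aryne-triggered anionic Fries acyl shift. No stereocentre is created. The step needs regiocontrol, and the C5 OMOM group beside the aryne supplies it, since its inductive pull and the distortion it imposes on the triple bond send the nucleophile to the far carbon C8a and leave the charge on C4a next to oxygen, while the symmetric origin of 9 rules out an isomeric aryne. It also needs acyl transfer to outrun protonation of the aryl anion, which the intramolecular four-membered transition state and the absence of any proton source other than the pre-neutralised acid should secure.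

Step 9
Reactants: 15 1-[3-(benzyloxy)-6-hydroxy-2,4-bis(methoxymethoxy)phenyl]-3-[3,4-bis(benzyloxy)phenyl]prop-2-yn-1-one (crude material may be used; any flavone already formed under the fluoride conditions is the product of this step)
Product: 17 6-(benzyloxy)-2-[3,4-bis(benzyloxy)phenyl]-5,7-bis(methoxymethoxy)-4H-chromen-4-one, via enaminone 16 (not isolated)
Conditions: Et2NH (5 equiv), EtOH, rt to 60 °C
Reagents that add atoms: none
Why: Aza-Michael addition of diethylamine to the ynone gives enaminone 16, whose β-carbon the chelated phenol then attacks in a 6-endo-trig oxa-Michael addition followed by loss of the amine, a pathway that leads to the flavone and bypasses the 5-exo-dig closure to an aurone that simple bases in protic media can cause.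

Step 10
Reactants: 17 6-(benzyloxy)-2-[3,4-bis(benzyloxy)phenyl]-5,7-bis(methoxymethoxy)-4H-chromen-4-one
Product: 18 6-(benzyloxy)-2-[3,4-bis(benzyloxy)phenyl]-5,7-dihydroxy-4H-chromen-4-one
Conditions: 3 M HCl (cat.), MeOH/THF, 50 °C
Reagents that add atoms: none
Why: Acid-catalysed methanolysis of the two MOM acetals is fast at 50 °C, whereas benzyl ethers and the chromone ring are stable to dilute HCl.

Step 11
Reactants: 18 6-(benzyloxy)-2-[3,4-bis(benzyloxy)phenyl]-5,7-dihydroxy-4H-chromen-4-one
Product: 19 6-(benzyloxy)-2-[3,4-bis(benzyloxy)phenyl]-5-hydroxy-4-oxo-4H-chromen-7-yl hydrogen sulfate (handled as its triethylammonium salt)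
Conditions: SO3·NMe3 (3 equiv), Et3N, MeCN, 80 °C
Reagents that add atoms: sulfur trioxide–trimethylamine complex, C[N+](C)(C)S(=O)(=O)[O-]
Why: O-sulfation of a phenol with a sulfur trioxide–amine complex should occur only at the acidic, free 7-OH, since the 5-OH is locked in a hydrogen bond to the C4 carbonyl and is known to resist sulfation in 5,7-dihydroxyflavones.

Step 12
Reactants: 19 6-(benzyloxy)-2-[3,4-bis(benzyloxy)phenyl]-5-hydroxy-4-oxo-4H-chromen-7-yl hydrogen sulfate
Product: 20 6-hydroxyluteolin 7-sulfate, 2-(3,4-dihydroxyphenyl)-5,6-dihydroxy-4-oxo-4H-chromen-7-yl hydrogen sulfate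
Conditions: H2 (1 atm), Pd/C, MeOH/THF, rt, under argon on work-up; then Dowex 50W (H+ form), 0 °C, freeze-drying
Reagents that add atoms: none
Why: Catalytic hydrogenolysis cleaves the three benzyl ethers under neutral conditions that should leave the aryl sulfate salt and the chromone C2–C3 double bond intact, and the acidic resin then exchanges the ammonium counter-ion for a proton.

**Compound list**

1 | 3,4,5-trihydroxybenzaldehyde | O=Cc1cc(O)c(O)c(O)c1 | starting material
2 | 4-(benzyloxy)-3,5-dihydroxybenzaldehyde | O=Cc1cc(O)c(OCc2ccccc2)c(O)c1 | intermediate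
3 | 4-(benzyloxy)-3,5-bis(methoxymethoxy)benzaldehyde | O=Cc1cc(OCOC)c(OCc2ccccc2)c(OCOC)c1 | intermediate
4 | 4-(benzyloxy)-3,5-bis(methoxymethoxy)phenyl formate | O=COc1cc(OCOC)c(OCc2ccccc2)c(OCOC)c1 | intermediate
5 | 4-(benzyloxy)-3,5-bis(methoxymethoxy)phenol | Oc1cc(OCOC)c(OCc2ccccc2)c(OCOC)c1 | intermediate
6 | 4-(benzyloxy)-2-bromo-3,5-bis(methoxymethoxy)phenol | Oc1cc(OCOC)c(OCc2ccccc2)c(OCOC)c1Br | intermediate
7 | [4-(benzyloxy)-2-bromo-3,5-bis(methoxymethoxy)phenoxy]trimethylsilane | C[Si](C)(C)Oc1cc(OCOC)c(OCc2ccccc2)c(OCOC)c1Br | intermediate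
8 | lithium 4-(benzyloxy)-3,5-bis(methoxymethoxy)-2-(trimethylsilyl)phenoxide | [Li+].[O-]c1cc(OCOC)c(OCc2ccccc2)c(OCOC)c1[Si](C)(C)C | intermediate
9 | 4-(benzyloxy)-3,5-bis(methoxymethoxy)-2-(trimethylsilyl)phenyl trifluoromethanesulfonate | COCOc1cc(OS(=O)(=O)C(F)(F)F)c([Si](C)(C)C)c(OCOC)c1OCc1ccccc1 | intermediate
10 | 3,4-bis(benzyloxy)benzaldehyde | O=Cc1ccc(OCc2ccccc2)c(OCc2ccccc2)c1 | starting material
11 | 1,2-bis(benzyloxy)-4-(2,2-dibromoethenyl)benzene | BrC(Br)=Cc1ccc(OCc2ccccc2)c(OCc2ccccc2)c1 | intermediate
12 | {[3,4-bis(benzyloxy)phenyl]ethynyl}lithium | [Li]C#Cc1ccc(OCc2ccccc2)c(OCc2ccccc2)c1 | intermediate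
13 | 3-[3,4-bis(benzyloxy)phenyl]prop-2-ynoic acid | OC(=O)C#Cc1ccc(OCc2ccccc2)c(OCc2ccccc2)c1 | intermediate
14 | 4-(benzyloxy)-3,5-bis(methoxymethoxy)-1,2-didehydrobenzene (aryne; triple bond between the former C–OTf and C–SiMe3 carbons) | COCOC1=CC#CC(OCOC)=C1OCc1ccccc1 | intermediate
15 | 1-[3-(benzyloxy)-6-hydroxy-2,4-bis(methoxymethoxy)phenyl]-3-[3,4-bis(benzyloxy)phenyl]prop-2-yn-1-one | O=C(C#Cc1ccc(OCc2ccccc2)c(OCc2ccccc2)c1)c1c(O)cc(OCOC)c(OCc2ccccc2)c1OCOC | intermediate
16 | (E)-1-[3-(benzyloxy)-6-hydroxy-2,4-bis(methoxymethoxy)phenyl]-3-[3,4-bis(benzyloxy)phenyl]-3-(diethylamino)prop-2-en-1-one | CCN(CC)/C(c1ccc(OCc2ccccc2)c(OCc2ccccc2)c1)=C/C(=O)c1c(O)cc(OCOC)c(OCc2ccccc2)c1OCOC | intermediate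
17 | 6-(benzyloxy)-2-[3,4-bis(benzyloxy)phenyl]-5,7-bis(methoxymethoxy)-4H-chromen-4-one | O=c1cc(-c2ccc(OCc3ccccc3)c(OCc3ccccc3)c2)oc2cc(OCOC)c(OCc3ccccc3)c(OCOC)c12 | intermediate
18 | 6-(benzyloxy)-2-[3,4-bis(benzyloxy)phenyl]-5,7-dihydroxy-4H-chromen-4-one | O=c1cc(-c2ccc(OCc3ccccc3)c(OCc3ccccc3)c2)oc2cc(O)c(OCc3ccccc3)c(O)c12 | intermediate
19 | 6-(benzyloxy)-2-[3,4-bis(benzyloxy)phenyl]-5-hydroxy-4-oxo-4H-chromen-7-yl hydrogen sulfate | O=c1cc(-c2ccc(OCc3ccccc3)c(OCc3ccccc3)c2)oc2cc(OS(=O)(=O)O)c(OCc3ccccc3)c(O)c12 | intermediate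
20 | 6-hydroxyluteolin 7-sulfate, 2-(3,4-dihydroxyphenyl)-5,6-dihydroxy-4-oxo-4H-chromen-7-yl hydrogen sulfate | O=c1cc(-c2ccc(O)c(O)c2)oc2cc(OS(=O)(=O)O)c(O)c(O)c12 | target

**Step count**

Total step count: 12.
Longest linear sequence: 10 steps (steps 1–5 and 8–12); the ring B acid takes 2 steps (6 and 7).

**Steps most likely to fail**

Step 8 (aryne insertion). Three processes could undermine it:
- protonation of the aryl anion before acyl transfer, which ends in plain O-arylation of the acid;
- thermal decarboxylation of the caesium arylpropiolate at 125 °C;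
- uncontrolled onward cyclisation of the ynone phenoxide in both the 5-exo and the 6-endo sense.

The fallback sets out from phenol 5 and dibromoalkene 11 and returns at flavone 17. Phenol 5 would be iodinated at one of its two equivalent ortho positions (N-iodosuccinimide, CH2Cl2, −20 °C) to 4-(benzyloxy)-2-iodo-3,5-bis(methoxymethoxy)phenol F1. Dibromoalkene 11 would be converted with n-BuLi (2 equiv, THF, −78 °C) and aqueous quench into 1,2-bis(benzyloxy)-4-ethynylbenzene F2. A carbonylative Sonogashira coupling of F1 with F2 (PdCl2(dppf) cat., CO 1 atm, Et2NH, 100 °C) would form ynone 15 in the flask, and the diethylamine present would close ring C as in step 9, giving 17 directly.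

Step 5 (retro-Brook and triflation, together with the bromination that feeds it). The concerns are:
- over-bromination or oxidation of the very electron-rich phenol in step 4;
- directed ortho-metalation or benzylic deprotonation competing with bromine–lithium exchange;
- incomplete O-to-C silyl migration and loss of silicon during triflation.

The fallback sets out from phenol 5 and returns at silyl triflate 9 without a bromide. Phenol 5 would be carbamoylated (Et2NCOCl, NaH, THF) to 4-(benzyloxy)-3,5-bis(methoxymethoxy)phenyl N,N-diethylcarbamate F3. Directed ortho-metalation (s-BuLi, TMEDA, THF, −78 °C) at the position flanked by the carbamate and a MOM ether, with TMSCl quench at −78 °C to forestall the anionic Fries shift, would give 4-(benzyloxy)-3,5-bis(methoxymethoxy)-2-(trimethylsilyl)phenyl N,N-diethylcarbamate F4. Reductive cleavage of the carbamate (LiAlH4, THF, 0 °C to rt) would release 4-(benzyloxy)-3,5-bis(methoxymethoxy)-2-(trimethylsilyl)phenol F5, which Tf2O and pyridine (CH2Cl2, 0 °C) would convert into 9.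

Step 11 (sulfation). The concerns are:
- incomplete conversion of the weakly nucleophilic 7-OH next to the 6-benzyloxy group;
- partial sulfation at O5 under forcing conditions;
- loss of the polar salt on purification and hydrolysis of the monoester during handling.

The fallback sets out from diol 18 and returns at target 20. Diol 18 would be treated with 2,2,2-trichloroethyl chlorosulfate (Et3N, DMAP, THF, 0 °C to rt) to give the neutral, chromatographable diester 6-(benzyloxy)-2-[3,4-bis(benzyloxy)phenyl]-5-hydroxy-4-oxo-4H-chromen-7-yl 2,2,2-trichloroethyl sulfate F6. Pd/C with HCO2NH4 under H2 in MeOH would then remove the trichloroethyl group and the three benzyl ethers together, and cation exchange as in step 12 would give 20.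

**Further compounds**

F1 | step 8 | 4-(benzyloxy)-2-iodo-3,5-bis(methoxymethoxy)phenol | Oc1cc(OCOC)c(OCc2ccccc2)c(OCOC)c1I
F2 | step 8 | 1,2-bis(benzyloxy)-4-ethynylbenzene | C#Cc1ccc(OCc2ccccc2)c(OCc2ccccc2)c1
F3 | step 5 | 4-(benzyloxy)-3,5-bis(methoxymethoxy)phenyl N,N-diethylcarbamate | CCN(CC)C(=O)Oc1cc(OCOC)c(OCc2ccccc2)c(OCOC)c1
F4 | step 5 | 4-(benzyloxy)-3,5-bis(methoxymethoxy)-2-(trimethylsilyl)phenyl N,N-diethylcarbamate | CCN(CC)C(=O)Oc1cc(OCOC)c(OCc2ccccc2)c(OCOC)c1[Si](C)(C)C
F5 | step 5 | 4-(benzyloxy)-3,5-bis(methoxymethoxy)-2-(trimethylsilyl)phenol | Oc1cc(OCOC)c(OCc2ccccc2)c(OCOC)c1[Si](C)(C)C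
F6 | step 11 | 6-(benzyloxy)-2-[3,4-bis(benzyloxy)phenyl]-5-hydroxy-4-oxo-4H-chromen-7-yl 2,2,2-trichloroethyl sulfate | O=c1cc(-c2ccc(OCc3ccccc3)c(OCc3ccccc3)c2)oc2cc(OS(=O)(=O)OCC(Cl)(Cl)Cl)c(OCc3ccccc3)c(O)c12
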